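In the south-east run at 120 min the readings leave a leftover: 26.1% starting material and 53.6% product, so 20.3% of the charge stands in neither column. Something holds it, and the late readings don't drift. We therefore reckon the flask from where the runs come to rest.

in all of them: gas phase 15 mM (held)

| charge | starting material | catalyst | remark | time |
|---|---|---|---|---|
| south-east | 0.025 M (fed, over 40 s) | 65 µM | run made earlier |  |
| south-west | 0.10 M (fed, over 40 s) | 65 µM | run made earlier |  |
| south | 0.050 M (fed, over 40 s) | 130 µM | run made earlier |  |
| flask | 0.050 M (fed, over 40 s) | 65 µM |  | 3.0 h |

| run | time / min | starting material / % | product / % |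
|---|---|---|---|
| south-east | 10.0 | 27.9 | 55.5 |
| south-east | 25.0 | 25.5 | 55.0 |
| south-east | 50.0 | 25.6 | 53.7 |
| south-east | 80.0 | 25.2 | 53.7 |
| south-east | 120 | 26.1 | 53.6 |
| south-west | 10.0 | 27.4 | 55.1 |
| south-west | 25.0 | 25.6 | 54.0 |
| south-west | 50.0 | 25.3 | 53.7 |
| south-west | 80.0 | 25.7 | 54.2 |
| south-west | 120 | 25.3 | 53.5 |
| south | 10.0 | 25.8 | 57.9 |
| south | 25.0 | 25.4 | 54.2 |
| south | 50.0 | 26.2 | 52.8 |
| south | 80.0 | 26.7 | 53.6 |
| south | 120 | 25.9 | 53.2 |

(scatter of a reading: 0.5 percentage points)

- share of the starting material used up at 3.0 h
- product at 3.0 h, in percent of the starting material charged

- the earlier runs were read with a standard deviation of 0.5 percentage points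
- at the start none of the gas phase is in solution
- what has gone from starting material into another species counts as reacted, even if it can come back

First round: we take the last readings of the two runs with the flask's catalyst, whose charges lie on either side of the flask's.

starting material 25.7%, product 53.6%

Second round: we put these back to sort the readings. South-west starting material at 10.0 min stands 1.7 percentage points above the first value, and south-east product at 25.0 min stands 1.4 points above it. Both are more than twice the scatter, so those readings were still moving. We average both runs from 50.0 min on.

starting material 25.5%, product 53.7%

The first of these is the rest share: the part of the charge still standing as starting material once the readings stop moving. We read it as thermodynamic control, an equilibrium at the held gas level.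

The second way is the south run, with the flask's charge but twice its catalyst. From 50.0 min on it gives 26.3%. The two ways part by 0.80 points, twice the scatter of such a difference. The south mean has fewer readings, and they wander without trend, so we keep the first way. The flask's 3.0 h is later than 50.0 min, so we commit to a conversion of 74.5% and product 53.7%.

The forecast says 74.3% and 53.6%, on the ground that “A plateau independent of concentration and catalyst is true equilibrium”; its conversion and ours differ by 0.20 points. The flask gives 74.6% and 53.4%.

    gas phase ⇌ dissolved gas, rate k1*(csat - [dissolved gas]) (kL = 0.950 /s)
    starting material + dissolved gas + catalyst ⇌ catalyst + product (K = 140 /M, k = 4200 /M²/s)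
    starting material ⇌ dormant form (K = 0.830, k = 0.00110 /s)

The flask has come to rest. Its starting material stands at 25.4% after 1.50 h, 25.4% after 3.00 h and 25.4% after 30.0 h, against our rest share of 25.5%. The dormant form holds 21.1% at the asked time. Left ten times as long, the flask gives a conversion of 74.6% and product 53.4%, and the later hour does not change the conversion.

For the neighbour with 1.6 × 10⁻⁴ M catalyst, the rest share gives a conversion of 74.5%. Computed, that neighbour gives 74.6%, with 25.4% starting material left.

The data are simulated on assumed constants, noise included.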